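**Plan**

- Retrosynthesis: the ketone is taken back to the carbinol and the two phenols to methoxymethyl (MOM) ethers; then both aryl–carbon bonds at the central carbon (C1–C and C1'–C) are cut together, leaving a one-carbon electrophile and two identical aryl anions.
- Enabling feature: the carbonyl carbon lies on the twofold axis of the benzophenone, and in each benzene ring C1 sits between the C2 oxygen and the C6 methoxyl, so a MOM ether at C2 and the C6 methoxyl together direct lithiation to that carbon.
- Forward: the arene is made in two steps from 2-hydroxy-4,6-dimethoxybenzaldehyde (formyl to methyl, then MOM protection); two equivalents of its lithio derivative are joined on ethyl formate; oxidation and acetal cleavage finish the route.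
- Rings: none is formed; both benzene rings come from the starting aldehyde.
- Stereochemistry: none; the target has no stereocentre, and the carbinol carbon of the coupling product carries two identical aryl groups.

Key step: step 3

Remark: the locants used for compound 4 are those of its name (methoxy at C1 and C5, methyl at C2, methoxymethoxy at C3, ring hydrogens at C4 and C6); compounds 1, 3 and 5 are catalogue chemicals.

**Route**

Step 1
Reactants: 1 2-hydroxy-4,6-dimethoxybenzaldehyde
Product: 2 3,5-dimethoxy-2-methylphenol
Conditions: H2 (1 atm), 10% Pd/C, AcOH, conc. HCl (cat.), rt
Reagents that add atoms: none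
Why: Catalytic hydrogenolysis of an electron-rich aryl aldehyde, in which the carbonyl is hydrogenated to the benzylic alcohol and its C–O bond, activated by the ortho-hydroxyl, the two methoxyls and the acid, is then cleaved on palladium to leave the methyl group, while the aryl ethers and the ring should stay untouched at room temperature and low pressure.

Step 2
Reactants: 2 3,5-dimethoxy-2-methylphenol; 3 chloromethyl methyl ether
Product: 4 1,5-dimethoxy-3-(methoxymethoxy)-2-methylbenzene
Conditions: NaH, DMF, 0 °C; then MOMCl, 0 °C → rt
Reagents that add atoms: chloromethyl methyl ether (3), COCCl
Why: Williamson-type O-alkylation of the sodium phenoxide with the reactive α-chloro ether should install the methoxymethyl acetal, which later directs the lithiation and is stable to organolithium and oxidation conditions.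

Step 3
Reactants: 4 1,5-dimethoxy-3-(methoxymethoxy)-2-methylbenzene (2 equiv); 5 ethyl formate (1 equiv)
Product: 8 bis[2-(methoxymethoxy)-4,6-dimethoxy-3-methylphenyl]methanol, via aryllithium 6 (not isolated), via aldehyde 7 (not isolated)
Conditions: n-BuLi (hexanes), THF, 0 °C → rt, 1 h; then HCO2Et (0.5 equiv), −78 °C → rt; H2O
Reagents that add atoms: ethyl formate (5), CCOC=O
Why: n-BuLi binds to the acetal oxygens of the methoxymethyl group of 4 and removes the ring proton at C4, between the methoxymethoxy and a methoxy group, to give aryllithium 6; 6 adds to the carbonyl of ethyl formate, the tetrahedral adduct expels ethoxide to give aldehyde 7, and a second molecule of 6 adds to 7 to give the lithium alkoxide of 8, which water protonates. The closest known reaction types are the directed ortho-lithiation of aryl methoxymethyl ethers and the double addition of aryllithiums to formate esters, the usual entry to symmetrical diaryl carbinols. No ring is closed, and no stereocentre is formed because the carbinol carbon carries two identical aryl groups. The step needs site selectivity (C4, not C6 between the two methoxyls) and a stop after two additions. The C2 methyl group turns the acetal chain toward C4, where its outer oxygen delivers the base, and turns the O-methyl of the C1 methoxyl toward C6, which shields that position and takes the coordinating lone pair away from it. Formate offers a single leaving group, so the sequence stops at the secondary alkoxide and no triaryl carbinol can arise.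

Step 4
Reactants: 8 bis[2-(methoxymethoxy)-4,6-dimethoxy-3-methylphenyl]methanol
Product: 9 bis[2-(methoxymethoxy)-4,6-dimethoxy-3-methylphenyl]methanone
Conditions: 2-iodoxybenzoic acid (IBX), DMSO, rt
Reagents that add atoms: none
Why: IBX oxidation of a secondary benzylic alcohol, which proceeds by ligand exchange at the hypervalent iodine and loss of the carbinol hydrogen, is known to tolerate benzhydrols with ortho substituents on both rings, and the near-neutral medium should leave the acetals, the aryl methyl groups and the electron-rich rings intact at room temperature.

Step 5
Reactants: 9 bis[2-(methoxymethoxy)-4,6-dimethoxy-3-methylphenyl]methanone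
Product: 10 2,2'-dihydroxy-4,4',6,6'-tetramethoxy-3,3'-dimethylbenzophenone, i.e. bis(2-hydroxy-4,6-dimethoxy-3-methylphenyl)methanone
Conditions: conc. HCl (3 equiv), MeOH, rt → 45 °C
Reagents that add atoms: none
Why: Acid-catalysed acetal cleavage (transacetalisation) should release both phenols, each then held by a hydrogen bond to the ketone, while methanol takes up the oxocarbenium ions as dimethoxymethane and the aryl methyl ethers are stable to dilute acid.

**Compound list**

1 | 2-hydroxy-4,6-dimethoxybenzaldehyde | COc1cc(O)c(C=O)c(OC)c1 | starting material
2 | 3,5-dimethoxy-2-methylphenol | COc1cc(O)c(C)c(OC)c1 | intermediate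
3 | chloromethyl methyl ether | COCCl | starting material
4 | 1,5-dimethoxy-3-(methoxymethoxy)-2-methylbenzene | COCOc1cc(OC)cc(OC)c1C | intermediate
5 | ethyl formate | CCOC=O | starting material
6 | [2-(methoxymethoxy)-4,6-dimethoxy-3-methylphenyl]lithium | [Li]c1c(OC)cc(OC)c(C)c1OCOC | intermediate (not isolated)
7 | 2-(methoxymethoxy)-4,6-dimethoxy-3-methylbenzaldehyde | COCOc1c(C)c(OC)cc(OC)c1C=O | intermediate (not isolated)
8 | bis[2-(methoxymethoxy)-4,6-dimethoxy-3-methylphenyl]methanol | COCOc1c(C)c(OC)cc(OC)c1C(O)c1c(OC)cc(OC)c(C)c1OCOC | intermediate
9 | bis[2-(methoxymethoxy)-4,6-dimethoxy-3-methylphenyl]methanone | COCOc1c(C)c(OC)cc(OC)c1C(=O)c1c(OC)cc(OC)c(C)c1OCOC | intermediate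
10 | 2,2'-dihydroxy-4,4',6,6'-tetramethoxy-3,3'-dimethylbenzophenone | COc1cc(OC)c(C(=O)c2c(OC)cc(OC)c(C)c2O)c(O)c1C | target

**Step count and risks**

Total step count: 5. Longest linear sequence: 5 steps (1 → 2 → 4 → 8 → 9 → 10).

Steps most likely to fail:

Step 3. Part of the metalation may occur at C6 between the two methoxyls. The coupling may also stall after the first addition, or the product alkoxide may transfer hydride to aldehyde 7, so that aldehyde, ketone and isomeric carbinols form side by side. The fallback sets out from phenol 2 and builds one half without lithiation and without formate. Magnesium-mediated ortho-formylation (MgCl2, Et3N, paraformaldehyde, MeCN, reflux) should place the formyl group at the only free position ortho to the hydroxyl and give 2-hydroxy-4,6-dimethoxy-3-methylbenzaldehyde F1. NaH and 3 in DMF then convert it into aldehyde 7, which is now isolated and purified. One equivalent of aryllithium 6, generated from 4 as in step 3, is added to 7 in THF at −78 °C, and the route is rejoined at carbinol 8. This fixes the substitution pattern of one ring independently of the lithiation and replaces the double addition by a single one.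

Step 4. Oxidation at a carbinol flanked by four ortho substituents may be slow, and the very electron-rich benzhydrol may ionise to the diarylmethyl cation, leading to ether formation or aryl–carbon cleavage. The fallback sets out from 4 and reaches the ketone oxidation level directly through a Weinreb ketone synthesis. Aryllithium 6 is treated with N-methoxy-N-methylcarbamoyl chloride in THF at −78 °C to give N-methoxy-2-(methoxymethoxy)-4,6-dimethoxy-N,3-dimethylbenzamide F2. A second portion of 6 adds to this amide to give the chelated lithium tetrahedral adduct F3, which is stable until aqueous work-up and then releases ketone 9, where the route is rejoined.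

Step 1. The reduction may stop at the hydroxymethyl stage, and in the acid the derived benzylic cation may condense with a second electron-rich ring; forcing conditions risk saturating the ring. The fallback sets out from 1 and changes both the order of events and the type of reduction. NaH and 3 in DMF give 2-(methoxymethoxy)-4,6-dimethoxybenzaldehyde F4. Wolff–Kishner reduction in the Huang-Minlon manner (N2H4·H2O, KOH, diethylene glycol, 120 °C then 190 °C) proceeds through the hydrazone F5 and loses dinitrogen under basic conditions that the acetal and the methyl ethers tolerate. This gives 4 directly, where the route is rejoined, with no benzylic cation involved.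

**Further compounds**

F1 | step 3 | 2-hydroxy-4,6-dimethoxy-3-methylbenzaldehyde | COc1cc(OC)c(C=O)c(O)c1C
F2 | step 4 | N-methoxy-2-(methoxymethoxy)-4,6-dimethoxy-N,3-dimethylbenzamide | CON(C)C(=O)c1c(OC)cc(OC)c(C)c1OCOC
F3 | step 4 | lithium bis[2-(methoxymethoxy)-4,6-dimethoxy-3-methylphenyl][methoxy(methyl)amino]methanolate | [Li+].[O-]C(N(C)OC)(c1c(OC)cc(OC)c(C)c1OCOC)c1c(OC)cc(OC)c(C)c1OCOC
F4 | step 1 | 2-(methoxymethoxy)-4,6-dimethoxybenzaldehyde | COCOc1cc(OC)cc(OC)c1C=O
F5 | step 1 | [2-(methoxymethoxy)-4,6-dimethoxyphenyl]methylidenehydrazine | COCOc1cc(OC)cc(OC)c1C=NN
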